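**Plan**

- Retrosynthesis: the ketone and the aldehyde are traced back to a silyl carbinol and a methyl ester. Ring B is then cut at C1'–C6' and C2'–C3' ([4+2]), the carbinol–alkyne bond is cut to a ring-A aldehyde and methyl propiolate, and the prenyl–CH2 bond to a β-keto ester dianion.
- Enabling feature: ring B carries hydroxyls on C3' and C5', the formyl carbon on C2' (ortho and para to them) and three contiguous carbon substituents on C6', C1' and C2'. This is the footprint of a 1,3-dioxygenated diene on an ynoate.
- Forward: ring A is bought as an arene and given Cl, a MOM ether and CHO, then extended to a 4-silyloxy ynoate. The prenylated 1-methoxy-1,3-bis(silyloxy)diene is made separately. Ring B is formed last by benzannulation, and redox adjustment and deprotection finish the synthesis.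
- Stereochemistry: the target has no stereogenic element. The one stereocentre on the way (the carbinol) is made racemic and is erased by oxidation. The 3Z diene geometry serves reactivity only.

Key step: step 9

Remark on the chemistry: the target SMILES has no stereocentre and no stereogenic double bond, so the compound is achiral and "single enantiomer" is taken to mean this one constitution.

**Route**

Step 1
Reactants: 1 3-methoxy-5-methylphenol
Product: 2 2-chloro-5-methoxy-3-methylphenol
Conditions: SO2Cl2 (1.0 equiv), 2,2,6,6-tetramethylpiperidine (5 mol %), toluene, 0 °C → rt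
Reagents that add atoms: sulfuryl chloride, O=S(=O)(Cl)Cl
Why: Electrophilic aromatic chlorination under secondary-amine catalysis, in which the N-chloroamine hydrogen-bonded to the phenol should deliver chlorine ortho to the hydroxyl; of the two ortho sites, C6 is also para to the methoxy group and is the usual site of substitution in orcinol derivatives, whereas C2 between the two oxygens is avoided.

Step 2
Reactants: 2 2-chloro-5-methoxy-3-methylphenol
Product: 3 2-chloro-5-methoxy-1-(methoxymethoxy)-3-methylbenzene
Conditions: NaH, MOMCl, THF–DMF, 0 °C → rt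
Reagents that add atoms: chloromethyl methyl ether (MOMCl), COCCl
Why: Williamson-type O-alkylation of the sodium phenoxide with the reactive α-chloro ether installs a MOM group that later directs metalation and is stable to the basic, hydridic and oxidative steps that follow.

Step 3
Reactants: 3 2-chloro-5-methoxy-1-(methoxymethoxy)-3-methylbenzene
Product: 5 3-chloro-6-methoxy-2-(methoxymethoxy)-4-methylbenzaldehyde, via aryllithium 4 (not isolated)
Conditions: n-BuLi, THF, 0 °C; then DMF, −78 °C → rt; aqueous work-up
Reagents that add atoms: N,N-dimethylformamide, CN(C)C=O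
Why: Directed ortho-metalation at the ring hydrogen flanked by OMOM and OMe (the cooperative site; the other ortho position of the MOM ether is blocked by chlorine, which has no ortho hydrogen, so no aryne can form), followed by formylation of the aryllithium with DMF.

Step 4
Reactants: 5 3-chloro-6-methoxy-2-(methoxymethoxy)-4-methylbenzaldehyde; 6 methyl propiolate
Product: 8 methyl 4-[3-chloro-6-methoxy-2-(methoxymethoxy)-4-methylphenyl]-4-hydroxybut-2-ynoate (racemic), via methyl 3-lithiopropiolate 7 (not isolated)
Conditions: 6, LiHMDS, THF, −78 °C; then 5, −78 °C; AcOH quench at −78 °C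
Reagents that add atoms: none
Why: 1,2-Addition of a lithium acetylide to an aldehyde; the lithiated propiolate is stable at −78 °C and small enough to reach the di-ortho-substituted formyl group, the cold acetic acid quench avoids base-mediated isomerisation of the γ-hydroxy ynoate, and the new carbinol centre is deliberately formed racemic.

Step 5
Reactants: 8 methyl 4-[3-chloro-6-methoxy-2-(methoxymethoxy)-4-methylphenyl]-4-hydroxybut-2-ynoate
Product: 9 methyl 4-(tert-butyldimethylsilyloxy)-4-[3-chloro-6-methoxy-2-(methoxymethoxy)-4-methylphenyl]but-2-ynoate (racemic)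
Conditions: TBSOTf (1.2 equiv), 2,6-lutidine, CH2Cl2, −78 → 0 °C
Reagents that add atoms: tert-butyldimethylsilyl triflate, CC(C)(C)[Si](C)(C)OS(=O)(=O)C(F)(F)F
Why: Silylation of a hindered secondary alcohol with a silyl triflate and a non-nucleophilic pyridine base, which avoids the redox isomerisation and conjugate addition that ynoates undergo with nucleophilic amines.

Step 6
Reactants: 10 methyl acetoacetate; 11 prenyl bromide (1-bromo-3-methylbut-2-ene)
Product: 13 methyl 7-methyl-3-oxooct-6-enoate, via acetoacetate dianion 12 (not isolated)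
Conditions: NaH, THF, 0 °C; n-BuLi, 0 °C; then 11, 0 °C → rt; aq. HCl quench
Reagents that add atoms: none
Why: γ-Alkylation of a β-keto ester dianion, in which the more basic terminal carbanion displaces the allylic bromide (SN2) and the α-position stays untouched.

Step 7
Reactants: 13 methyl 7-methyl-3-oxooct-6-enoate
Product: 14 methyl 7-methyl-3-(trimethylsilyloxy)octa-2,6-dienoate (2E/2Z mixture, of no consequence)
Conditions: TMSCl, Et3N, hexane, rt
Reagents that add atoms: chlorotrimethylsilane, C[Si](C)(C)Cl
Why: Soft enolisation and O-silylation of the β-keto ester gives the mono silyl enol ether required for the subsequent γ-deprotonation.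

Step 8
Reactants: 14 methyl 7-methyl-3-(trimethylsilyloxy)octa-2,6-dienoate
Product: 16 (3Z)-1-methoxy-7-methyl-1,3-bis(trimethylsilyloxy)octa-1,3,6-triene (C1=C2 geometry uncontrolled and irrelevant), via lithium dienolate 15 (not isolated)
Conditions: LDA, THF, −78 °C; TMSCl, −78 → 0 °C; non-aqueous work-up (pentane, filtration), used crude
Reagents that add atoms: chlorotrimethylsilane, C[Si](C)(C)Cl
Why: γ-Deprotonation of the vinylogous ester gives an extended dienolate that is O-silylated to the 1,3-bis(silyloxy)diene; the 3Z geometry (OTMS and CH2 cis) is the normal outcome for 4-alkyl dienes of this class and turns the prenyl chain to the outside of the s-cis diene.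

Step 9
Reactants: 9 methyl 4-(tert-butyldimethylsilyloxy)-4-[3-chloro-6-methoxy-2-(methoxymethoxy)-4-methylphenyl]but-2-ynoate; 16 (3Z)-1-methoxy-7-methyl-1,3-bis(trimethylsilyloxy)octa-1,3,6-triene
Product: 18 methyl 2-{(tert-butyldimethylsilyloxy)[3-chloro-6-methoxy-2-(methoxymethoxy)-4-methylphenyl]methyl}-4,6-dihydroxy-3-(3-methylbut-2-enyl)benzoate (racemic), via cyclohexadiene cycloadduct 17 (not isolated)
Conditions: 16 (3 equiv), toluene (concentrated), 120 °C, sealed tube; then 0.1 M HCl, THF–MeOH, 0 °C
Reagents that add atoms: none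
Why: Thermal normal-electron-demand Diels–Alder reaction between the electron-rich 1-methoxy-1,3-bis(silyloxy)diene and the ynoate, asynchronous, with the prenyl-bearing diene terminus C4 bonding first to the ynoate β-carbon (C1'–C6') and the ketene-acetal carbon C1 to the α-carbon (C2'–C3'). The closest known reaction type is the benzannulation of 1-alkoxy-1,3-bis(silyloxy)dienes with acetylenic esters to give β-resorcylates. Ring B is closed by this intermolecular [4+2] cycloaddition as cyclohexa-1,4-diene 17, which aromatises by 1,4-elimination of methanol from the mixed ketal carbon and the C6' hydrogen, followed by hydrolysis of the two aryl silyl ethers. No lasting stereocentre is created: the two sp3 ring carbons of 17 disappear on aromatisation and the carbinol centre is racemic from step 4. The step needs regioselectivity, which is secured by keeping the future ketone as a silyl carbinol so that the ester is the only π-acceptor and polarises the alkyne for attack at the β-carbon; it also needs an s-cis diene, which the 3Z geometry permits.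

Step 10
Reactants: 18 methyl 2-{(tert-butyldimethylsilyloxy)[3-chloro-6-methoxy-2-(methoxymethoxy)-4-methylphenyl]methyl}-4,6-dihydroxy-3-(3-methylbut-2-enyl)benzoate
Product: 19 methyl 2-{(tert-butyldimethylsilyloxy)[3-chloro-6-methoxy-2-(methoxymethoxy)-4-methylphenyl]methyl}-4,6-bis(methoxymethoxy)-3-(3-methylbut-2-enyl)benzoate (racemic)
Conditions: NaH (2.5 equiv), MOMCl (2.5 equiv), DMF, 0 °C → rt
Reagents that add atoms: chloromethyl methyl ether (MOMCl), COCCl
Why: Double Williamson O-alkylation of the bis-phenoxide; NaH is needed for the hydroxyl hydrogen-bonded to the ester, and capping both phenols prepares the hydride and oxidation steps.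

Step 11
Reactants: 19 methyl 2-{(tert-butyldimethylsilyloxy)[3-chloro-6-methoxy-2-(methoxymethoxy)-4-methylphenyl]methyl}-4,6-bis(methoxymethoxy)-3-(3-methylbut-2-enyl)benzoate
Product: 20 {2-{(tert-butyldimethylsilyloxy)[3-chloro-6-methoxy-2-(methoxymethoxy)-4-methylphenyl]methyl}-4,6-bis(methoxymethoxy)-3-(3-methylbut-2-enyl)phenyl}methanol (racemic)
Conditions: LiAlH4, THF, 0 °C → rt; Rochelle-salt work-up
Reagents that add atoms: none
Why: Hydride reduction of a hindered benzoate to the benzylic alcohol, assisted by the chelating ortho MOM ether; the silyl ether, MOM ethers, aryl chloride and trisubstituted alkene are inert to LiAlH4.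

Step 12
Reactants: 20 {2-{(tert-butyldimethylsilyloxy)[3-chloro-6-methoxy-2-(methoxymethoxy)-4-methylphenyl]methyl}-4,6-bis(methoxymethoxy)-3-(3-methylbut-2-enyl)phenyl}methanol
Product: 21 [3-chloro-6-methoxy-2-(methoxymethoxy)-4-methylphenyl][2-(hydroxymethyl)-3,5-bis(methoxymethoxy)-6-(3-methylbut-2-enyl)phenyl]methanol (racemic)
Conditions: TBAF, THF, rt → 45 °C; chromatography on Et3N-buffered silica
Reagents that add atoms: none
Why: Fluoride-mediated Si–O cleavage frees the secondary carbinol, and the basic medium avoids acid-induced cyclodehydration of the 1,4-diol to a phthalan.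

Step 13
Reactants: 21 [3-chloro-6-methoxy-2-(methoxymethoxy)-4-methylphenyl][2-(hydroxymethyl)-3,5-bis(methoxymethoxy)-6-(3-methylbut-2-enyl)phenyl]methanol
Product: 22 2-[3-chloro-6-methoxy-2-(methoxymethoxy)-4-methylbenzoyl]-4,6-bis(methoxymethoxy)-3-(3-methylbut-2-enyl)benzaldehyde
Conditions: (COCl)2 (4 equiv), DMSO (8 equiv), CH2Cl2, −78 °C; then Et3N, −78 → 0 °C
Reagents that add atoms: none
Why: Swern oxidation, in which both hydroxyls are converted to alkoxysulfonium ions at −78 °C before base is added, so that no carbonyl coexists with a free neighbouring hydroxyl and lactol formation with over-oxidation to the phthalide is avoided, as in known conversions of 2-(hydroxymethyl)benzhydrols into 2-aroylbenzaldehydes.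

Step 14
Reactants: 22 2-[3-chloro-6-methoxy-2-(methoxymethoxy)-4-methylbenzoyl]-4,6-bis(methoxymethoxy)-3-(3-methylbut-2-enyl)benzaldehyde
Product: 23 Pestalone F, 2-(3-chloro-2-hydroxy-6-methoxy-4-methylbenzoyl)-4,6-dihydroxy-3-(3-methylbut-2-enyl)benzaldehyde
Conditions: 3 M aq. HCl, THF, 40 °C
Reagents that add atoms: none
Why: Acid-catalysed hydrolysis of the three aryl MOM acetals under dilute aqueous HCl, the standard method for MOM-protected ortho-prenyl phenols; the aqueous rather than methanolic medium should keep the keto-aldehyde from being trapped as a cyclic acetal.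

**Compound list**

1 | 3-methoxy-5-methylphenol | COc1cc(C)cc(O)c1 | starting material
2 | 2-chloro-5-methoxy-3-methylphenol | COc1cc(C)c(Cl)c(O)c1 | intermediate
3 | 2-chloro-5-methoxy-1-(methoxymethoxy)-3-methylbenzene | COCOc1cc(OC)cc(C)c1Cl | intermediate
4 | [3-chloro-6-methoxy-2-(methoxymethoxy)-4-methylphenyl]lithium (not isolated) | [Li]c1c(OC)cc(C)c(Cl)c1OCOC | intermediate
5 | 3-chloro-6-methoxy-2-(methoxymethoxy)-4-methylbenzaldehyde | COc1cc(C)c(Cl)c(OCOC)c1C=O | intermediate
6 | methyl propiolate | C#CC(=O)OC | starting material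
7 | methyl 3-lithiopropiolate (not isolated) | [Li]C#CC(=O)OC | intermediate
8 | methyl 4-[3-chloro-6-methoxy-2-(methoxymethoxy)-4-methylphenyl]-4-hydroxybut-2-ynoate (racemic) | COc1cc(C)c(Cl)c(OCOC)c1C(O)C#CC(=O)OC | intermediate
9 | methyl 4-(tert-butyldimethylsilyloxy)-4-[3-chloro-6-methoxy-2-(methoxymethoxy)-4-methylphenyl]but-2-ynoate (racemic) | COc1cc(C)c(Cl)c(OCOC)c1C(O[Si](C)(C)C(C)(C)C)C#CC(=O)OC | intermediate
10 | methyl acetoacetate | COC(=O)CC(C)=O | starting material
11 | prenyl bromide (1-bromo-3-methylbut-2-ene) | CC(C)=CCBr | starting material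
12 | lithium sodium dianion of methyl acetoacetate (not isolated) | [Li+].[Na+].C=C([O-])C=C([O-])OC | intermediate
13 | methyl 7-methyl-3-oxooct-6-enoate | COC(=O)CC(=O)CCC=C(C)C | intermediate
14 | methyl 7-methyl-3-(trimethylsilyloxy)octa-2,6-dienoate (2E/2Z mixture) | COC(=O)C=C(O[Si](C)(C)C)CCC=C(C)C | intermediate
15 | lithium (3Z)-1-methoxy-7-methyl-3-(trimethylsilyloxy)octa-1,3,6-trien-1-olate (not isolated) | [Li+].COC([O-])=CC(/O[Si](C)(C)C)=C/CC=C(C)C | intermediate
16 | (3Z)-1-methoxy-7-methyl-1,3-bis(trimethylsilyloxy)octa-1,3,6-triene (C1=C2 geometry undefined) | COC(O[Si](C)(C)C)=CC(/O[Si](C)(C)C)=C/CC=C(C)C | intermediate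
17 | methyl 2-{(tert-butyldimethylsilyloxy)[3-chloro-6-methoxy-2-(methoxymethoxy)-4-methylphenyl]methyl}-6-methoxy-3-(3-methylbut-2-enyl)-4,6-bis(trimethylsilyloxy)cyclohexa-1,4-diene-1-carboxylate (diastereomer mixture, not isolated) | COC1(O[Si](C)(C)C)C=C(O[Si](C)(C)C)C(CC=C(C)C)C(C(O[Si](C)(C)C(C)(C)C)c2c(OC)cc(C)c(Cl)c2OCOC)=C1C(=O)OC | intermediate
18 | methyl 2-{(tert-butyldimethylsilyloxy)[3-chloro-6-methoxy-2-(methoxymethoxy)-4-methylphenyl]methyl}-4,6-dihydroxy-3-(3-methylbut-2-enyl)benzoate (racemic) | COc1cc(C)c(Cl)c(OCOC)c1C(O[Si](C)(C)C(C)(C)C)c1c(C(=O)OC)c(O)cc(O)c1CC=C(C)C | intermediate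
19 | methyl 2-{(tert-butyldimethylsilyloxy)[3-chloro-6-methoxy-2-(methoxymethoxy)-4-methylphenyl]methyl}-4,6-bis(methoxymethoxy)-3-(3-methylbut-2-enyl)benzoate (racemic) | COc1cc(C)c(Cl)c(OCOC)c1C(O[Si](C)(C)C(C)(C)C)c1c(C(=O)OC)c(OCOC)cc(OCOC)c1CC=C(C)C | intermediate
20 | {2-{(tert-butyldimethylsilyloxy)[3-chloro-6-methoxy-2-(methoxymethoxy)-4-methylphenyl]methyl}-4,6-bis(methoxymethoxy)-3-(3-methylbut-2-enyl)phenyl}methanol (racemic) | COc1cc(C)c(Cl)c(OCOC)c1C(O[Si](C)(C)C(C)(C)C)c1c(CO)c(OCOC)cc(OCOC)c1CC=C(C)C | intermediate
21 | [3-chloro-6-methoxy-2-(methoxymethoxy)-4-methylphenyl][2-(hydroxymethyl)-3,5-bis(methoxymethoxy)-6-(3-methylbut-2-enyl)phenyl]methanol (racemic) | COc1cc(C)c(Cl)c(OCOC)c1C(O)c1c(CO)c(OCOC)cc(OCOC)c1CC=C(C)C | intermediate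
22 | 2-[3-chloro-6-methoxy-2-(methoxymethoxy)-4-methylbenzoyl]-4,6-bis(methoxymethoxy)-3-(3-methylbut-2-enyl)benzaldehyde | COc1cc(C)c(Cl)c(OCOC)c1C(=O)c1c(C=O)c(OCOC)cc(OCOC)c1CC=C(C)C | intermediate
23 | Pestalone F, 2-(3-chloro-2-hydroxy-6-methoxy-4-methylbenzoyl)-4,6-dihydroxy-3-(3-methylbut-2-enyl)benzaldehyde | COc1cc(C)c(Cl)c(O)c1C(=O)c1c(C=O)c(O)cc(O)c1CC=C(C)C | target

**Step count**

Total: 14 steps. Longest linear sequence: 11 steps (steps 1–5 and 9–14); the diene branch (steps 6–8) joins at step 9.

**Steps most likely to fail**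

1. Step 9. The cycloaddition may stall because the ynoate β-carbon is shielded by the aryl(silyloxy)methyl group, so that the diene is lost to silyl migration and hydrolysis before it adds.
Fallback, setting out from diene 16 and arene 3 and returning at diol 21: ring A is attached after the benzannulation instead of before it. Diene 16 would be heated with the small dienophile methyl 4,4-diethoxybut-2-ynoate F1, made from commercial 3,3-diethoxyprop-1-yne with n-BuLi and methyl chloroformate. This should give the cycloadduct methyl 2-(diethoxymethyl)-6-methoxy-3-(3-methylbut-2-enyl)-4,6-bis(trimethylsilyloxy)cyclohexa-1,4-diene-1-carboxylate F2, which is not isolated. Aqueous HCl in THF would aromatise it, desilylate it and hydrolyse the acetal to methyl 2-formyl-4,6-dihydroxy-3-(3-methylbut-2-enyl)benzoate F3. NaH and MOMCl would then give methyl 2-formyl-4,6-bis(methoxymethoxy)-3-(3-methylbut-2-enyl)benzoate F4. Aryllithium 4, generated from 3 as in step 3, would add to the formyl group of F4 at −78 °C, and the resulting alkoxide should lactonise onto the neighbouring ester to give 3-[3-chloro-6-methoxy-2-(methoxymethoxy)-4-methylphenyl]-5,7-bis(methoxymethoxy)-4-(3-methylbut-2-enyl)-2-benzofuran-1(3H)-one F5. LiAlH4 in THF would open F5 to diol 21, where the route resumes at step 13.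

2. Step 13. The two alcohols may be oxidised one after the other instead of together, so that the aldehyde formed first is captured by the still-free secondary hydroxyl as a lactol and over-oxidised to the phthalide. Ionisation of the activated, doubly benzylic alkoxysulfonium ion with closure to a cyclic ether is a second possible pathway.
Fallback, setting out from diol 21 and returning at keto-aldehyde 22: the ketone is made first and the aldehyde last, so no lactol can be oxidised. TBSCl and imidazole in CH2Cl2 at 0 °C should silylate only the accessible primary hydroxyl, giving [2-(tert-butyldimethylsilyloxymethyl)-3,5-bis(methoxymethoxy)-6-(3-methylbut-2-enyl)phenyl][3-chloro-6-methoxy-2-(methoxymethoxy)-4-methylphenyl]methanol F6. Dess–Martin periodinane with NaHCO3 would oxidise the hindered carbinol to [2-(tert-butyldimethylsilyloxymethyl)-3,5-bis(methoxymethoxy)-6-(3-methylbut-2-enyl)phenyl][3-chloro-6-methoxy-2-(methoxymethoxy)-4-methylphenyl]methanone F7. TBAF would free [3-chloro-6-methoxy-2-(methoxymethoxy)-4-methylphenyl][2-(hydroxymethyl)-3,5-bis(methoxymethoxy)-6-(3-methylbut-2-enyl)phenyl]methanone F8, whose hemiketal form cannot be oxidised further. A second Dess–Martin oxidation would then give 22.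

3. Step 1. Chlorine may be delivered para to the free hydroxyl (C4, between OMe and Me) in competition with the catalyst-directed ortho attack, or a second chlorine may be introduced, leaving isomers that are hard to separate.
Fallback, setting out from phenol 1 and returning at chlorophenol 2: the directing principle is changed from catalyst control to substrate control by masking the phenol. Ac2O and pyridine would give 3-methoxy-5-methylphenyl acetate F9, in which the methoxy group is the strongest donor. NCS in MeCN with catalytic HCl should then chlorinate para to the methoxy group to give 2-chloro-5-methoxy-3-methylphenyl acetate F10. K2CO3 in MeOH would remove the acetate to give 2.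

**Further compounds**

F1 | step 9 | methyl 4,4-diethoxybut-2-ynoate | CCOC(OCC)C#CC(=O)OC
F2 | step 9 | methyl 2-(diethoxymethyl)-6-methoxy-3-(3-methylbut-2-enyl)-4,6-bis(trimethylsilyloxy)cyclohexa-1,4-diene-1-carboxylate (diastereomer mixture, not isolated) | CCOC(OCC)C1=C(C(=O)OC)C(OC)(O[Si](C)(C)C)C=C(O[Si](C)(C)C)C1CC=C(C)C
F3 | step 9 | methyl 2-formyl-4,6-dihydroxy-3-(3-methylbut-2-enyl)benzoate | COC(=O)c1c(O)cc(O)c(CC=C(C)C)c1C=O
F4 | step 9 | methyl 2-formyl-4,6-bis(methoxymethoxy)-3-(3-methylbut-2-enyl)benzoate | COC(=O)c1c(OCOC)cc(OCOC)c(CC=C(C)C)c1C=O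
F5 | step 9 | 3-[3-chloro-6-methoxy-2-(methoxymethoxy)-4-methylphenyl]-5,7-bis(methoxymethoxy)-4-(3-methylbut-2-enyl)-2-benzofuran-1(3H)-one (racemic) | COc1cc(C)c(Cl)c(OCOC)c1C1OC(=O)c2c(OCOC)cc(OCOC)c(CC=C(C)C)c21
F6 | step 13 | [2-(tert-butyldimethylsilyloxymethyl)-3,5-bis(methoxymethoxy)-6-(3-methylbut-2-enyl)phenyl][3-chloro-6-methoxy-2-(methoxymethoxy)-4-methylphenyl]methanol (racemic) | COc1cc(C)c(Cl)c(OCOC)c1C(O)c1c(CO[Si](C)(C)C(C)(C)C)c(OCOC)cc(OCOC)c1CC=C(C)C
F7 | step 13 | [2-(tert-butyldimethylsilyloxymethyl)-3,5-bis(methoxymethoxy)-6-(3-methylbut-2-enyl)phenyl][3-chloro-6-methoxy-2-(methoxymethoxy)-4-methylphenyl]methanone | COc1cc(C)c(Cl)c(OCOC)c1C(=O)c1c(CO[Si](C)(C)C(C)(C)C)c(OCOC)cc(OCOC)c1CC=C(C)C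
F8 | step 13 | [3-chloro-6-methoxy-2-(methoxymethoxy)-4-methylphenyl][2-(hydroxymethyl)-3,5-bis(methoxymethoxy)-6-(3-methylbut-2-enyl)phenyl]methanone | COc1cc(C)c(Cl)c(OCOC)c1C(=O)c1c(CO)c(OCOC)cc(OCOC)c1CC=C(C)C
F9 | step 1 | 3-methoxy-5-methylphenyl acetate | COc1cc(C)cc(OC(C)=O)c1
F10 | step 1 | 2-chloro-5-methoxy-3-methylphenyl acetate | COc1cc(C)c(Cl)c(OC(C)=O)c1
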